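**Assumptions (one line each):** 2‑Methylresorcinol is the cheap aromatic feedstock. Simple reagents (MeI, Ph3P=CH2, etc.) are listed under "Reagents that add atoms" and not numbered. The enantiomeric purity of 5 is upgraded to >98% ee by crystallization, since proline gives moderate ee.

## Retrosynthetic overview
- α‑Onocerin (13) comes from double Wittig methylenation of the C2‑symmetric 1,6‑diketone 12, which converts both C8 carbonyls into the exocyclic methylenes.
- 12 comes from reductive β,β‑hydrodimerization of the α‑methylene ketone 11. This forms the central C11–C11′ bond and both C9 stereocenters in one step.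
- 11 comes from 9, by SeO2 allylic oxidation then MnO2. This moves the oxygen from C9 to C8 and leaves the C11 methylene, so the C9 carbonyl of the Wieland–Miescher ketone (WMK) is used as the source of C11.
- 9 comes from (S)‑WMK (5) by chemoselective methylenation, Stork reductive methylation, gem‑dimethylation and reduction.
- Ring order: ring B is the dearomatized resorcinol ring (hydrogenation). Ring A is then built by the desymmetrizing proline Robinson annulation. No other rings are formed.

## Route

**Step 1**
Reactants: 1 (2‑methylresorcinol)
Product: 2 (2‑methylcyclohexane‑1,3‑dione)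
Conditions: H2 (50 bar), Raney Ni, aq. NaOH, 50 °C; then HCl
Reagents that add atoms: none (H2 adds only H)
Why: Catalytic hydrogenation dearomatizes resorcinol through its dione/enolate tautomer. Base stops over‑reduction to the diol. This gives the prochiral dione.

**Step 2**
Reactants: 2 (2‑methylcyclohexane‑1,3‑dione), 3 (methyl vinyl ketone)
Product: 4 (2‑methyl‑2‑(3‑oxobutyl)cyclohexane‑1,3‑dione)
Conditions: H2O, 80 °C (or cat. Et3N, neat)
Reagents that add atoms: none (3 is the reactant)
Why: The acidic dione adds to MVK by Michael addition. This builds the achiral, mirror‑symmetric triketone whose symmetry is broken in Step 3.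

**Step 3**
Reactants: 4
Product: 5 ((S)‑Wieland–Miescher ketone)
Conditions: (S)‑proline (35 mol%), DMSO, rt; then TsOH (cat.), PhH, reflux
Reagents that add atoms: none
Why: This is a Hajos–Parrish–Eder–Sauer–Wiechert (Robinson) annulation. The proline enamine attacks one of the two enantiotopic ring carbonyls through a carboxylic‑acid‑assisted Houk–List transition state. This desymmetrization creates the C10 quaternary center with the natural (10β‑Me) configuration. TsOH then dehydrates the ketol to the enone.

**Step 4**
Reactants: 5
Product: 6 (C9‑methylene enone)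
Conditions: Ph3PCH3Br, t‑BuOK, THF, 0 °C → rt
Reagents that add atoms: methyltriphenylphosphonium bromide, C[P+](c1ccccc1)(c1ccccc1)c1ccccc1.[Br-] (delivers =CH2)
Why: Wittig methylenation is chemoselective for the saturated C9 ketone, because the enone carbonyl is deactivated by conjugation. This installs C11 and leaves the ring‑A enone for Step 5.

**Step 5**
Reactants: 6
Product: 7 (trans‑fused 4α‑methyl‑3‑ketone, 9(11)‑ene)
Conditions: Li, NH3(l)/THF, –78 °C; then MeI
Reagents that add atoms: MeI, CI
Why: Stork reductive alkylation. Dissolving‑metal reduction protonates C5 axially and anti to the C10 methyl, giving the trans (5α‑H) ring fusion. The resulting C3/C4 lithium enolate is methylated at C4 (4α, equatorial). The isolated exocyclic alkene survives.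

**Step 6**
Reactants: 7
Product: 8 (4,4,10β‑trimethyl‑3‑keto‑9(11)‑ene)
Conditions: t‑BuOK, MeI, t‑BuOH/THF, 0 °C → rt
Reagents that add atoms: MeI, CI
Why: The thermodynamic enolate forms toward the more substituted C4, and a second C‑methylation gives the gem‑dimethyl group. C5 is not epimerized.

**Step 7**
Reactants: 8
Product: 9 (3β‑hydroxy‑4,4,10β‑trimethyl‑trans‑decalin, 9(11)‑ene)
Conditions: NaBH4, MeOH, 0 °C
Reagents that add atoms: none
Why: Hydride attacks axially from the α face, since the axial 4β‑ and 10β‑methyls block the β face. This gives the equatorial 3β‑OH.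

**Step 8**
Reactants: 9
Product: 10 (8‑hydroxy‑9(11)‑ene; C8 epimers, which are irrelevant)
Conditions: SeO2 (20 mol%), TBHP, CH2Cl2, rt
Reagents that add atoms: tert‑butyl hydroperoxide, CC(C)(C)OO (oxygen source)
Why: Riley allylic oxidation proceeds by an ene reaction then [2,3]‑sigmatropic shift. The only allylic C–H is on C8, because C10 is quaternary. The exocyclic methylene is retained, and the new C8 stereocenter is destroyed in Step 9.

**Step 9**
Reactants: 10
Product: 11 (8‑oxo‑9(11)‑ene, an α‑methylene ketone)
Conditions: activated MnO2, CH2Cl2, rt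
Reagents that add atoms: none
Why: MnO2 selectively oxidizes the allylic alcohol. The hindered, non‑allylic 3‑OH is untouched. 11 is carried on immediately because α‑methylene ketones are polymerization‑prone.

**Step 10**
Reactants: 11 (2 equiv)
Product: 12 (C2‑symmetric 1,6‑diketone bis‑3β‑ol)
Conditions: SmI2 (1.1 equiv per enone), HMPA, THF, –78 °C, slow addition of 11; then sat. aq. NH4Cl
Reagents that add atoms: none (protonation adds H only)
Why: Proposed new method: SET reduction gives a radical anion with spin at the unhindered terminal C11 (β‑CH2). Two such radicals couple C11–C11′ to give a bis‑Sm(III) enolate. Kinetic protonation at C9 from the α face (anti to the axial 10β‑Me) gives 9α‑H and an equatorial C11 chain, which is also the thermodynamic epimer. The closest known chemistry is Baizer hydrodimerization of acrylonitrile and methacrylate, and SmI2 reductive dimerization of enoates.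

**Step 11**
Reactants: 12
Product: 13 (α‑onocerin)
Conditions: Ph3PCH3Br (10 equiv), t‑BuOK (10 equiv), toluene, 80 °C
Reagents that add atoms: methyltriphenylphosphonium bromide, C[P+](c1ccccc1)(c1ccccc1)c1ccccc1.[Br-] (2 × =CH2)
Why: Wittig methylenation of both C8 ketones gives the 8(17)‑exocyclic alkenes. Any residual C9 epimer equilibrates under the basic conditions to the equatorial (natural) configuration, and the free hindered 3‑OH is tolerated by the excess ylide.

## Compound list
1 | 2‑methylresorcinol | Cc1c(O)cccc1O | starting material
2 | 2‑methylcyclohexane‑1,3‑dione | CC1C(=O)CCCC1=O | intermediate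
3 | methyl vinyl ketone | C=CC(C)=O | starting material
4 | 2‑methyl‑2‑(3‑oxobutyl)cyclohexane‑1,3‑dione | CC(=O)CCC1(C)C(=O)CCCC1=O | intermediate
5 | (S)‑Wieland–Miescher ketone | O=C1CC[C@]2(C)C(=O)CCCC2=C1 | intermediate
6 | (R)‑8a‑methyl‑1‑methylene‑hexahydronaphthalen‑6‑one (9‑methylene enone) | O=C1CC[C@]2(C)C(=C)CCCC2=C1 | intermediate
7 | trans‑4α‑methyl‑3‑keto‑9(11)‑ene | O=C1CC[C@]2(C)C(=C)CCC[C@H]2[C@@H]1C | intermediate
8 | 4,4,10β‑trimethyl‑3‑keto‑9(11)‑ene | O=C1CC[C@]2(C)C(=C)CCC[C@H]2C1(C)C | intermediate
9 | 3β‑hydroxy‑4,4,10β‑trimethyl‑trans‑decalin, 9(11)‑ene | O[C@H]1CC[C@]2(C)C(=C)CCC[C@H]2C1(C)C | intermediate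
10 | 8‑hydroxy analogue of 9 (C8 epimers) | O[C@H]1CC[C@]2(C)C(=C)C(O)CC[C@H]2C1(C)C | intermediate
11 | 8‑oxo‑9(11)‑ene (α‑methylene ketone) | O[C@H]1CC[C@]2(C)C(=C)C(=O)CC[C@H]2C1(C)C | intermediate
12 | C2‑symmetric 1,6‑diketone dimer of 11 | O[C@H]1CC[C@]2(C)[C@@H](CC[C@H]3C(=O)CC[C@H]4C(C)(C)[C@@H](O)CC[C@]34C)C(=O)CC[C@H]2C1(C)C | intermediate
13 | α‑onocerin | C=C1CC[C@H]2C(C)(C)[C@@H](O)CC[C@]2(C)[C@H]1CC[C@H]1C(=C)CC[C@H]2C(C)(C)[C@@H](O)CC[C@]12C | target

## Totals
Total steps: 11. Longest linear sequence: 11.

**Three steps most likely to fail**
1. **Step 10 (hydrodimerization).** Over‑reduction to the 11‑methyl ketone, polymerization of 11, or SmI2 protonation by the free 3‑OH could compete.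
   - Fallback: change the bond construction. Convert 11 by conjugate iodination (TMSI) to the β‑iodoketone, then form C11–C11′ by Ni(bpy)/Zn reductive sp3–sp3 homocoupling via alkyl radicals, under non‑basic conditions.
2. **Step 4 (chemoselective Wittig on WMK).** Methylenation could occur at the enone carbonyl or at both carbonyls.
   - Fallback: selectively ketalize the saturated C9 ketone of 5, carry out Steps 5–7 on the ketal, then deprotect and do the Wittig on the C9 ketone. This adds two steps.
3. **Step 11 (bis‑methylenation of the hindered diketone).** Conversion may be incomplete, or base may cause aldol side reactions.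
   - Fallback: use Peterson olefination. Add Me3SiCH2MgCl/CeCl3 to both ketones, then eliminate the β‑hydroxysilane with KH or BF3·OEt2.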